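**Plan**

- Retrosynthesis first cuts the three ester C–O bonds (acyl at O4, acyl at O5, acetyl at O3), then removes the C1=C2 unsaturation and returns C3 to a ketone, which leaves a 3-oxocyclohexanecarboxylate.
- The enabling feature is ring carbon C2 (shikimate numbering: C1 carries CO2Me, C3 the acetate, C4 and C5 the branched esters, C6 is CH2). It is an unsubstituted CH between ester-bearing C1 and oxygenated C3, so cutting C2–C3 and rejoining C1–C3 contracts the ring to a 2-oxocyclopentanecarboxylate with C2 as an exocyclic CH2Br on C1.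
- The five-membered ring is then cut at C1–C3 (Dieckmann) and at C1–C6 (Wittig) down to the four-carbon chain C3–C6.
- Forward: tartrate chain (C3–C6), Wittig extension (C1 and its ester), Dieckmann closure of the five-membered ring, CH2Br2 brings C2, radical expansion gives the six-membered ring, then alkene, C3 adjustment and three acylations.
- Stereochemistry: C4 and C5 are the carbinol centres of dimethyl D-tartrate (S,S), told apart as PMB and TBS ethers. C3 comes from a substrate-controlled Luche reduction followed by Mitsunobu inversion with acetic acid. The side-chain centres are bought with the two acids.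

Key step: step 10

Remark: C1 of 10, 11, 12 and 13 forms without control and is carried as a mixture of epimers (10 partly as its enol), so the SMILES leave it undefined; the centre becomes sp2 in 14. Ring positions are given in the shikimate numbering of the target, also for acyclic and five-membered precursors. PMB = 4-methoxybenzyl, TBS = tert-butyldimethylsilyl.

**Step 1**
Reactants: 1 dimethyl D-tartrate
Product: 2 dimethyl (2S,3S)-2-hydroxy-3-[(4-methoxybenzyl)oxy]butanedioate
Conditions: Ag2O (1.5 equiv), PMBCl (1.1 equiv), CH2Cl2, rt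
Reagents that add atoms: 4-methoxybenzyl chloride COc1ccc(CCl)cc1
Why: Ag2O-mediated Williamson-type etherification of a symmetrical diol is known to stop at the monoether, the two hydroxyls of the C2-symmetric diester are equivalent so no regiochemistry arises, and the non-basic medium leaves both α-stereocentres alone.

**Step 2**
Reactants: 2 dimethyl (2S,3S)-2-hydroxy-3-[(4-methoxybenzyl)oxy]butanedioate
Product: 3 methyl (2S,3R)-3,4-dihydroxy-2-[(4-methoxybenzyl)oxy]butanoate
Conditions: BH3·SMe2 (1.05 equiv), NaBH4 (5 mol %), THF, 0 °C to rt; MeOH quench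
Reagents that add atoms: none
Why: In this hydroxyl-directed borane reduction of an α-hydroxy ester the free hydroxyl forms an alkoxyborane that delivers hydride through a five-membered chelate to its own ester only, so the ester beside the PMB ether should survive and no stereocentre is touched.

**Step 3**
Reactants: 3 methyl (2S,3R)-3,4-dihydroxy-2-[(4-methoxybenzyl)oxy]butanoate
Product: 4 methyl (2S,3R)-3,4-bis[(tert-butyldimethylsilyl)oxy]-2-[(4-methoxybenzyl)oxy]butanoate
Conditions: TBSOTf (2.4 equiv), 2,6-lutidine, CH2Cl2, −78 to 0 °C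
Reagents that add atoms: tert-butyldimethylsilyl triflate CC(C)(C)[Si](C)(C)OS(=O)(=O)C(F)(F)F
Why: Silyl ether formation with a silyl triflate and a hindered pyridine base covers the primary and the flanked secondary hydroxyl alike, and does so faster than the γ-hydroxy ester can lactonise.

**Step 4**
Reactants: 4 methyl (2S,3R)-3,4-bis[(tert-butyldimethylsilyl)oxy]-2-[(4-methoxybenzyl)oxy]butanoate
Product: 5 methyl (2S,3R)-3-[(tert-butyldimethylsilyl)oxy]-4-hydroxy-2-[(4-methoxybenzyl)oxy]butanoate
Conditions: HF·pyridine, pyridine, THF, 0 °C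
Reagents that add atoms: none
Why: Selective desilylation with buffered HF·pyridine cleaves the unhindered primary silyl ether much faster than the flanked secondary one, and the PMB ether and the ester are inert to it.

**Step 5**
Reactants: 5 methyl (2S,3R)-3-[(tert-butyldimethylsilyl)oxy]-4-hydroxy-2-[(4-methoxybenzyl)oxy]butanoate
Product: 6 methyl (2S,3S)-3-[(tert-butyldimethylsilyl)oxy]-2-[(4-methoxybenzyl)oxy]-4-oxobutanoate
Conditions: Dess–Martin periodinane, NaHCO3, CH2Cl2, 0 °C to rt; used crude
Reagents that add atoms: none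
Why: Dess–Martin oxidation under bicarbonate buffer takes the primary alcohol to the aldehyde without acid or base strong enough to epimerise the α-silyloxy centre.

**Step 6**
Reactants: 6 methyl (2S,3S)-3-[(tert-butyldimethylsilyl)oxy]-2-[(4-methoxybenzyl)oxy]-4-oxobutanoate; 7 methyl (triphenylphosphoranylidene)acetate
Product: 8 dimethyl (2E,4R,5S)-4-[(tert-butyldimethylsilyl)oxy]-5-[(4-methoxybenzyl)oxy]hex-2-enedioate
Conditions: 7 (1.2 equiv), CH2Cl2, rt
Reagents that add atoms: none
Why: Wittig olefination with a stabilised ylide in an aprotic solvent adds the two carbons that become C1 and its ester, mainly as the E-enoate, and the geometry is irrelevant because the alkene is saturated next.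

**Step 7**
Reactants: 8 dimethyl (2E,4R,5S)-4-[(tert-butyldimethylsilyl)oxy]-5-[(4-methoxybenzyl)oxy]hex-2-enedioate
Product: 9 dimethyl (2S,3R)-3-[(tert-butyldimethylsilyl)oxy]-2-[(4-methoxybenzyl)oxy]hexanedioate
Conditions: H2 (1 atm), Pd/C (10 wt % Pd), pyridine (0.5 equiv), EtOAc, rt
Reagents that add atoms: none
Why: Heterogeneous hydrogenation saturates the conjugated alkene, while pyridine poisons the catalyst toward benzylic C–O hydrogenolysis so that the PMB ether and the allylic silyl ether should be kept.

**Step 8**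
Reactants: 9 dimethyl (2S,3R)-3-[(tert-butyldimethylsilyl)oxy]-2-[(4-methoxybenzyl)oxy]hexanedioate
Product: 10 methyl (3S,4R)-4-[(tert-butyldimethylsilyl)oxy]-3-[(4-methoxybenzyl)oxy]-2-oxocyclopentane-1-carboxylate
Conditions: LiN(SiMe3)2 (1.2 equiv), THF, −78 to 0 °C; AcOH quench
Reagents that add atoms: none
Why: In this Dieckmann condensation the hindered amide should deprotonate the open CH2 next to the remote ester (C1) in preference to the flanked alkoxy-bearing C4, the enolate closes 5-exo-trig on the more electrophilic α-alkoxy ester (C3), and only this direction gives a product with an acidic C1–H, whose enolate drives the equilibrium and blocks enolisation toward C4 and loss of the C5 silyloxy group.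

**Step 9**
Reactants: 10 methyl (3S,4R)-4-[(tert-butyldimethylsilyl)oxy]-3-[(4-methoxybenzyl)oxy]-2-oxocyclopentane-1-carboxylate
Product: 11 methyl (3S,4R)-1-(bromomethyl)-4-[(tert-butyldimethylsilyl)oxy]-3-[(4-methoxybenzyl)oxy]-2-oxocyclopentane-1-carboxylate
Conditions: NaH (1.0 equiv), THF–DMPU, 0 °C; CH2Br2 (10 equiv), 50 °C
Reagents that add atoms: dibromomethane BrCBr
Why: C-alkylation of the stabilised β-keto ester enolate by SN2 at CH2Br2 (large excess, so only one bromide is displaced) installs the future C2; the neopentyl-like product does not react again, no excess base is present to enolise it toward C4, and the quaternary C1 needs no control.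

**Step 10**
Reactants: 11 methyl (3S,4R)-1-(bromomethyl)-4-[(tert-butyldimethylsilyl)oxy]-3-[(4-methoxybenzyl)oxy]-2-oxocyclopentane-1-carboxylate
Product: 12 methyl (4S,5R)-5-[(tert-butyldimethylsilyl)oxy]-4-[(4-methoxybenzyl)oxy]-3-oxocyclohexane-1-carboxylate
Conditions: Bu3SnH (1.3 equiv) and AIBN (0.2 equiv) by syringe pump over 6 h, benzene (0.01 M), 80 °C
Reagents that add atoms: none
Why: The tributyltin radical abstracts bromine from 11 and the primary exocyclic radical (C2) adds 3-exo-trig to the adjacent ring ketone (C3), closing a bicyclo[3.1.0] cyclopropyloxy radical. β-Scission of the internal C1–C3 bond relieves the cyclopropane strain, so the new C2–C3 bond stays and the five-membered ring becomes the six-membered ketone; this is the Dowd–Beckwith ring expansion known for 1-(halomethyl)-2-oxocycloalkanecarboxylates. Scission goes toward C1 because it gives a tertiary, ester-stabilised radical, whereas cleavage toward C4 would leave a cyclopropanone and cleavage back toward C2 only regenerates the primary radical. Hydrogen transfer from Bu3SnH to the planar C1 radical creates that centre without useful control (the face anti to the C5 silyl ether is expected to lead), which is harmless because C1 becomes sp2 in step 11. The selectivity needed is rearrangement over direct reduction of the primary radical, secured by a low stationary Bu3SnH concentration (slow addition, high dilution) and by the ester that makes the fragmentation fast. The neutral medium leaves the tartrate-derived C4 and C5 centres and the β-silyloxy ketone, which would eliminate under base, untouched.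

**Step 11**
Reactants: 12 methyl (4S,5R)-5-[(tert-butyldimethylsilyl)oxy]-4-[(4-methoxybenzyl)oxy]-3-oxocyclohexane-1-carboxylate
Product: 14 methyl (4S,5R)-5-[(tert-butyldimethylsilyl)oxy]-4-[(4-methoxybenzyl)oxy]-3-oxocyclohex-1-ene-1-carboxylate, via trimethylsilyl enol ether 13 (not isolated)
Conditions: LiN(iPr)2 (1.1 equiv), TMSCl (in situ quench), THF, −78 °C; then Pd(OAc)2 (1.1 equiv), MeCN, rt
Reagents that add atoms: chlorotrimethylsilane C[Si](C)(C)Cl (its silyl group is carried by 13 only and is lost on the way to 14)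
Why: In this Saegusa–Ito oxidation the amide base with internal silyl trapping should enolise the ketone kinetically at the open C2 methylene and not at the flanked alkoxy-bearing C4, and the palladium enolate formed at C2 has its only β-hydrogen on C1, so β-hydride elimination places the alkene between C1 and C2 in conjugation with both carbonyls.

**Step 12**
Reactants: 14 methyl (4S,5R)-5-[(tert-butyldimethylsilyl)oxy]-4-[(4-methoxybenzyl)oxy]-3-oxocyclohex-1-ene-1-carboxylate
Product: 15 methyl (3S,4R,5R)-5-[(tert-butyldimethylsilyl)oxy]-3-hydroxy-4-[(4-methoxybenzyl)oxy]cyclohex-1-ene-1-carboxylate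
Conditions: NaBH4, CeCl3·7H2O, MeOH, −78 °C
Reagents that add atoms: none
Why: Luche reduction gives clean 1,2-reduction of the enone, hydride should enter along the pseudoaxial trajectory of the half-chair in which O4 and O5 are equatorial and so give the equatorial C3 alcohol trans to O4 (substrate control), and the cold neutral medium avoids aromatisation of the dehydroshikimate.

**Step 13**
Reactants: 15 methyl (3S,4R,5R)-5-[(tert-butyldimethylsilyl)oxy]-3-hydroxy-4-[(4-methoxybenzyl)oxy]cyclohex-1-ene-1-carboxylate
Product: 16 methyl (3R,4R,5R)-3-acetoxy-5-[(tert-butyldimethylsilyl)oxy]-4-[(4-methoxybenzyl)oxy]cyclohex-1-ene-1-carboxylate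
Conditions: PPh3, DIAD, AcOH, THF, 0 °C to rt
Reagents that add atoms: acetic acid CC(=O)O
Why: In this Mitsunobu esterification acetate displaces the oxyphosphonium of the secondary allylic alcohol by SN2 with inversion, turning the 3,4-trans alcohol into the 3,4-cis acetate of the target, while SN2′ attack is disfavoured because the distal alkene carbon is fully substituted and conjugated to the ester.

**Step 14**
Reactants: 16 methyl (3R,4R,5R)-3-acetoxy-5-[(tert-butyldimethylsilyl)oxy]-4-[(4-methoxybenzyl)oxy]cyclohex-1-ene-1-carboxylate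
Product: 17 methyl (3R,4S,5R)-3-acetoxy-5-hydroxy-4-[(4-methoxybenzyl)oxy]cyclohex-1-ene-1-carboxylate
Conditions: HF·pyridine, THF, 0 °C to rt
Reagents that add atoms: none
Why: Fluoride-driven desilylation under mildly acidic conditions leaves the allylic acetate, the PMB ether and the enoate alone, and since the neighbouring O4 carries an ether no acyl group can migrate onto the freed O5 from that side.

**Step 15**
Reactants: 17 methyl (3R,4S,5R)-3-acetoxy-5-hydroxy-4-[(4-methoxybenzyl)oxy]cyclohex-1-ene-1-carboxylate; 18 (S)-3-methylpentanoic acid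
Product: 19 methyl (3R,4S,5R)-3-acetoxy-4-[(4-methoxybenzyl)oxy]-5-{[(3S)-3-methylpentanoyl]oxy}cyclohex-1-ene-1-carboxylate
Conditions: 18 (1.5 equiv), DCC, DMAP (0.2 equiv), CH2Cl2, 0 °C to rt
Reagents that add atoms: none
Why: Steglich esterification (carbodiimide activation, DMAP acyl transfer) acylates the secondary alcohol, and the stereocentre of the acid is β to the carbonyl and cannot epimerise.

**Step 16**
Reactants: 19 methyl (3R,4S,5R)-3-acetoxy-4-[(4-methoxybenzyl)oxy]-5-{[(3S)-3-methylpentanoyl]oxy}cyclohex-1-ene-1-carboxylate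
Product: 20 methyl (3R,4S,5R)-3-acetoxy-4-hydroxy-5-{[(3S)-3-methylpentanoyl]oxy}cyclohex-1-ene-1-carboxylate
Conditions: DDQ (1.3 equiv), CH2Cl2–pH 7 buffer (10:1), 0 °C; used directly
Reagents that add atoms: none
Why: Oxidative PMB cleavage by DDQ goes through the benzylic oxocarbenium ion, which water hydrolyses, and the buffered neutral medium leaves the three esters in place and gives little chance for acyl migration onto the freed O4.

**Step 17**
Reactants: 20 methyl (3R,4S,5R)-3-acetoxy-4-hydroxy-5-{[(3S)-3-methylpentanoyl]oxy}cyclohex-1-ene-1-carboxylate; 21 (R)-2-methylbutanoic acid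
Product: 22 methyl (3R,4S,5R)-3-acetoxy-4-{[(2R)-2-methylbutanoyl]oxy}-5-{[(3S)-3-methylpentanoyl]oxy}cyclohex-1-ene-1-carboxylate
Conditions: 21 (2 equiv), DCC, DMAP (0.1 equiv), CH2Cl2, 0 °C to rt
Reagents that add atoms: none
Why: Steglich esterification run cold with little DMAP should acylate the last hydroxyl without enolising the α-stereocentre of the acid, completing the target with C3, C4 and C5 unchanged.

**Compound list**

1 | dimethyl D-tartrate, dimethyl (2S,3S)-2,3-dihydroxybutanedioate | COC(=O)[C@@H](O)[C@H](O)C(=O)OC | starting material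
2 | dimethyl (2S,3S)-2-hydroxy-3-[(4-methoxybenzyl)oxy]butanedioate | COC(=O)[C@@H](O)[C@H](OCc1ccc(OC)cc1)C(=O)OC | intermediate
3 | methyl (2S,3R)-3,4-dihydroxy-2-[(4-methoxybenzyl)oxy]butanoate | OC[C@@H](O)[C@H](OCc1ccc(OC)cc1)C(=O)OC | intermediate
4 | methyl (2S,3R)-3,4-bis[(tert-butyldimethylsilyl)oxy]-2-[(4-methoxybenzyl)oxy]butanoate | CC(C)(C)[Si](C)(C)OC[C@@H](O[Si](C)(C)C(C)(C)C)[C@H](OCc1ccc(OC)cc1)C(=O)OC | intermediate
5 | methyl (2S,3R)-3-[(tert-butyldimethylsilyl)oxy]-4-hydroxy-2-[(4-methoxybenzyl)oxy]butanoate | OC[C@@H](O[Si](C)(C)C(C)(C)C)[C@H](OCc1ccc(OC)cc1)C(=O)OC | intermediate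
6 | methyl (2S,3S)-3-[(tert-butyldimethylsilyl)oxy]-2-[(4-methoxybenzyl)oxy]-4-oxobutanoate | O=C[C@@H](O[Si](C)(C)C(C)(C)C)[C@H](OCc1ccc(OC)cc1)C(=O)OC | intermediate
7 | methyl (triphenylphosphoranylidene)acetate | COC(=O)C=P(c1ccccc1)(c1ccccc1)c1ccccc1 | starting material
8 | dimethyl (2E,4R,5S)-4-[(tert-butyldimethylsilyl)oxy]-5-[(4-methoxybenzyl)oxy]hex-2-enedioate | COC(=O)/C=C/[C@@H](O[Si](C)(C)C(C)(C)C)[C@H](OCc1ccc(OC)cc1)C(=O)OC | intermediate
9 | dimethyl (2S,3R)-3-[(tert-butyldimethylsilyl)oxy]-2-[(4-methoxybenzyl)oxy]hexanedioate | COC(=O)CC[C@@H](O[Si](C)(C)C(C)(C)C)[C@H](OCc1ccc(OC)cc1)C(=O)OC | intermediate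
10 | methyl (3S,4R)-4-[(tert-butyldimethylsilyl)oxy]-3-[(4-methoxybenzyl)oxy]-2-oxocyclopentane-1-carboxylate (C1 epimers and enol) | COC(=O)C1C[C@@H](O[Si](C)(C)C(C)(C)C)[C@H](OCc2ccc(OC)cc2)C1=O | intermediate
11 | methyl (3S,4R)-1-(bromomethyl)-4-[(tert-butyldimethylsilyl)oxy]-3-[(4-methoxybenzyl)oxy]-2-oxocyclopentane-1-carboxylate (both C1 epimers) | COC(=O)C1(CBr)C[C@@H](O[Si](C)(C)C(C)(C)C)[C@H](OCc2ccc(OC)cc2)C1=O | intermediate
12 | methyl (4S,5R)-5-[(tert-butyldimethylsilyl)oxy]-4-[(4-methoxybenzyl)oxy]-3-oxocyclohexane-1-carboxylate (both C1 epimers) | COC(=O)C1CC(=O)[C@@H](OCc2ccc(OC)cc2)[C@H](O[Si](C)(C)C(C)(C)C)C1 | intermediate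
13 | methyl (4S,5R)-5-[(tert-butyldimethylsilyl)oxy]-4-[(4-methoxybenzyl)oxy]-3-[(trimethylsilyl)oxy]cyclohex-2-ene-1-carboxylate (not isolated) | COC(=O)C1C=C(O[Si](C)(C)C)[C@@H](OCc2ccc(OC)cc2)[C@H](O[Si](C)(C)C(C)(C)C)C1 | intermediate
14 | methyl (4S,5R)-5-[(tert-butyldimethylsilyl)oxy]-4-[(4-methoxybenzyl)oxy]-3-oxocyclohex-1-ene-1-carboxylate | COC(=O)C1=CC(=O)[C@@H](OCc2ccc(OC)cc2)[C@H](O[Si](C)(C)C(C)(C)C)C1 | intermediate
15 | methyl (3S,4R,5R)-5-[(tert-butyldimethylsilyl)oxy]-3-hydroxy-4-[(4-methoxybenzyl)oxy]cyclohex-1-ene-1-carboxylate (O3 trans to O4) | COC(=O)C1=C[C@H](O)[C@@H](OCc2ccc(OC)cc2)[C@H](O[Si](C)(C)C(C)(C)C)C1 | intermediate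
16 | methyl (3R,4R,5R)-3-acetoxy-5-[(tert-butyldimethylsilyl)oxy]-4-[(4-methoxybenzyl)oxy]cyclohex-1-ene-1-carboxylate (O3 cis to O4) | COC(=O)C1=C[C@@H](OC(C)=O)[C@@H](OCc2ccc(OC)cc2)[C@H](O[Si](C)(C)C(C)(C)C)C1 | intermediate
17 | methyl (3R,4S,5R)-3-acetoxy-5-hydroxy-4-[(4-methoxybenzyl)oxy]cyclohex-1-ene-1-carboxylate | COC(=O)C1=C[C@@H](OC(C)=O)[C@@H](OCc2ccc(OC)cc2)[C@H](O)C1 | intermediate
18 | (S)-3-methylpentanoic acid | CC[C@H](C)CC(=O)O | starting material
19 | methyl (3R,4S,5R)-3-acetoxy-4-[(4-methoxybenzyl)oxy]-5-{[(3S)-3-methylpentanoyl]oxy}cyclohex-1-ene-1-carboxylate | CC[C@H](C)CC(=O)O[C@@H]1CC(C(=O)OC)=C[C@@H](OC(C)=O)[C@H]1OCc1ccc(OC)cc1 | intermediate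
20 | methyl (3R,4S,5R)-3-acetoxy-4-hydroxy-5-{[(3S)-3-methylpentanoyl]oxy}cyclohex-1-ene-1-carboxylate | CC[C@H](C)CC(=O)O[C@@H]1CC(C(=O)OC)=C[C@@H](OC(C)=O)[C@H]1O | intermediate
21 | (R)-2-methylbutanoic acid | CC[C@@H](C)C(=O)O | starting material
22 | methyl (3R,4S,5R)-3-acetoxy-4-{[(2R)-2-methylbutanoyl]oxy}-5-{[(3S)-3-methylpentanoyl]oxy}cyclohex-1-ene-1-carboxylate | CC[C@H](C)CC(=O)O[C@@H]1CC(C(=O)OC)=C[C@@H](OC(C)=O)[C@H]1OC(=O)[C@H](C)CC | target

**Count**

Total steps: 17. Longest linear sequence: 17 steps (1 to 22).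

**Steps most likely to fail**

Step 10. Hydrogen transfer from Bu3SnH to the primary radical may outrun its closure on the ketone, or the radical may take a benzylic hydrogen from the PMB ether by a 1,6-shift; either way the unexpanded five-membered ketone would result. The fallback sets out from 10 and inserts the same CH2 without a free radical or a hydride donor, by zinc-carbenoid chain extension. Et2Zn and CH2I2 in CH2Cl2 at 0 °C convert the zinc enolate of 10 into its C1-zinciomethyl derivative, which closes on the C3 carbonyl to the bicyclic ethylzinc cyclopropoxide F1 (not isolated). This fragments across the same C1–C3 bond to the zinc enolate of the six-membered keto ester, and aqueous NH4Cl then releases 12, where the route is rejoined.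

Step 11. The base may enolise the ketone toward C4 instead of C2, after which the C5 silyloxy group is expelled, and the dehydroshikimate product may aromatise on contact with base. The fallback sets out from 12 and avoids any strong base. Enamine-catalysed α-selenenylation (N-(phenylseleno)phthalimide, pyrrolidine 20 mol %, CH2Cl2, rt) should go through the less substituted enamine toward C2 and give the 2-(phenylselanyl) ketone F2. Oxidation with H2O2 and pyridine in CH2Cl2 at 0 °C and syn-elimination of the selenoxide toward C1–H then gives 14, where the route is rejoined.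

Step 9. Substitution of the hindered enolate at CH2Br2 may be slow and accompanied by O-alkylation, and on prolonged heating the product may enolise toward C4 and lose its silyloxy group. The fallback sets out from 10 and builds the halomethyl group in two mild stages. Aldol addition to aqueous formaldehyde (KHCO3, THF, rt) gives the hydroxymethyl keto ester F3, and I2, PPh3 and imidazole in toluene at 60 °C turn it into the iodomethyl keto ester F4. F4 is then submitted to the conditions of step 10, the iodide being at least as good a radical precursor as the bromide, and the route is rejoined at 12.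

**Further compounds**

F1 | step 10 | methyl (2S,3R)-3-[(tert-butyldimethylsilyl)oxy]-1-[(ethylzincio)oxy]-2-[(4-methoxybenzyl)oxy]bicyclo[3.1.0]hexane-5-carboxylate (not isolated) | CC[Zn]OC12CC1(C(=O)OC)C[C@@H](O[Si](C)(C)C(C)(C)C)[C@@H]2OCc1ccc(OC)cc1
F2 | step 11 | methyl (4S,5R)-5-[(tert-butyldimethylsilyl)oxy]-4-[(4-methoxybenzyl)oxy]-3-oxo-2-(phenylselanyl)cyclohexane-1-carboxylate | COC(=O)C1C([Se]c2ccccc2)C(=O)[C@@H](OCc2ccc(OC)cc2)[C@H](O[Si](C)(C)C(C)(C)C)C1
F3 | step 9 | methyl (3S,4R)-4-[(tert-butyldimethylsilyl)oxy]-1-(hydroxymethyl)-3-[(4-methoxybenzyl)oxy]-2-oxocyclopentane-1-carboxylate | COC(=O)C1(CO)C[C@@H](O[Si](C)(C)C(C)(C)C)[C@H](OCc2ccc(OC)cc2)C1=O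
F4 | step 9 | methyl (3S,4R)-4-[(tert-butyldimethylsilyl)oxy]-1-(iodomethyl)-3-[(4-methoxybenzyl)oxy]-2-oxocyclopentane-1-carboxylate | COC(=O)C1(CI)C[C@@H](O[Si](C)(C)C(C)(C)C)[C@H](OCc2ccc(OC)cc2)C1=O
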